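The vinyl-oxirane corner of the ten-membered ring, C16=C5–C4(O)C3, is read as an oxidised 2-substituted 1,3-diene. That is the retron of enyne metathesis, so everything rests on the C3=C4 disconnection. The precursor already holds ring A (C1, C10–C14) and the γ-lactone (C7, C8, C17, C19, O). It carries a vinyl carbinol at C2 and a propargylic chloride at C6. One ruthenium-catalysed operation under ethylene converts the alkyne C5≡C4 into the diene, plants the exocyclic methylene C16 and closes the carbocycle C1–C10 as its Z-olefin. Afterwards only oxygen atoms and acetyl groups are added. A D-glucose-derived ulose supplies C7–C10 and relays the stereochemistry.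

Key step: step 13

Remark: briarane numbering is used (C15 on C1, C16 on C5, C18 on C17, C20 on C11); α/β refer to the usual drawing with C15 β, also for open-chain precursors; TBS = tert-butyldimethylsilyl.

Step 1
Reactants: 1 (E)-4-(dimethylamino)but-3-en-2-one
Product: 2 (E)-1-(dimethylamino)pent-1-en-3-one
Conditions: LiN(iPr)2 (LDA), THF, −78 °C; MeI, −78 → 0 °C
Reagents that add atoms: iodomethane, CI
Why: Kinetic α′-deprotonation of the vinylogous amide at its only enolisable carbon followed by SN2 enolate alkylation should add the carbon that becomes C20; no stereocentre is formed.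

Step 2
Reactants: 2 (E)-1-(dimethylamino)pent-1-en-3-one
Product: 3 (1E,3Z)-3-(TBS-oxy)-N,N-dimethylpenta-1,3-dien-1-amine (C14, C13, C12, C11, C20)
Conditions: KN(SiMe3)2 (KHMDS), THF, −78 °C; TBSCl, −78 °C → rt
Reagents that add atoms: tert-butyldimethylsilyl chloride, CC(C)(C)[Si](C)(C)Cl
Why: O-silylation of the cross-conjugated potassium enolate (silyl enol ether formation) should give the 1-amino-3-siloxy diene, its Z enol ether geometry following from the Z(O)-enolate that a hindered amide base forms from an ethyl ketone.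

Step 3
Reactants: 4 1,2:5,6-di-O-isopropylidene-α-D-ribo-hexofuranos-3-ulose; 5 methyl propanoate
Product: 7 methyl (2R)-2-(3-O-TBS-1,2:5,6-di-O-isopropylidene-α-D-allofuranos-3-C-yl)propanoate (sugar C2–C5 = C7–C10; 8α-OTBS; 17R), via lithium aldolate 6 (not isolated)
Conditions: LiN(iPr)2 (LDA), 5, THF–DMPU, −78 °C; 4; then TBSOTf, −78 → 0 °C
Reagents that add atoms: tert-butyldimethylsilyl triflate, CC(C)(C)[Si](C)(C)OS(=O)(=O)C(F)(F)F
Why: In this ester-enolate aldol addition with in situ O-silylation the nucleophile can reach the ketone only from the convex face anti to the 1,2-acetonide, which sets C8 (allo), and a chair Zimmerman–Traxler transition state of the Z(O)-enolate with the bulkier C9 side equatorial should give 17R.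

Step 4
Reactants: 7 branched allofuranose TBS ether
Product: 8 C10 aldehyde (3-C-branched 3-O-TBS-1,2-O-isopropylidene-α-D-ribo-pentodialdo-1,4-furanose)
Conditions: H5IO6, EtOAc, 0 °C → rt
Reagents that add atoms: none
Why: Periodic acid should hydrolyse the more labile terminal acetonide and cleave the freed glycol (periodate glycol cleavage), leaving the fused 1,2-acetonide, the tertiary silyl ether and C9 untouched.

Step 5
Reactants: 8 C10 aldehyde; 9 2-(triphenylphosphoranylidene)propanal
Product: 10 (E)-enal OHC(C2)–C1(C15)=C10H–C9 (furanose C4)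
Conditions: toluene, 80 °C
Reagents that add atoms: none
Why: Wittig olefination with a stabilised ylide should give the E-trisubstituted enal, which places C15 cis to C9 and so encodes the later trans relation of C2 and C9.

Step 6
Reactants: 10 (E)-enal; 3 amino siloxy diene; 11 vinylmagnesium bromide
Product: 14 ring A enone (cyclohex-13-en-12-one; 1β-Me, 10β-furanosyl, 11α-Me; 2β-hydroxyallyl at C1), via Diels–Alder adduct 12 (not isolated), via vinyl carbinol 13 (not isolated)
Conditions: toluene, 60 °C; then CH2=CHMgBr, THF, −78 °C; then 1 N HCl, THF, 0 °C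
Reagents that add atoms: none
Why: A normal-demand Diels–Alder reaction should join the nucleophilic diene terminus C11 to the enal β-carbon C10 and C14 to C1, the E-olefin fixing C2 trans to C9 and A(1,3) strain with C15 holding H9 in the olefin plane so that the diene adds anti to the bulky quaternary C8 and sets C1 and C10; Grignard 1,2-addition to the aldehyde of the still masked enone then follows the Felkin–Anh model (C10 large, reinforced by magnesium chelation to the cis C14 amine) to give the 2β-carbinol, and dilute acid hydrolyses the silyl enol ether and eliminates dimethylamine (E1cB).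

Step 7
Reactants: 14 ring A enone (11α-Me)
Product: 17 11β-methyl-12β-allylic alcohol, via dilithium dienolate 15 (not isolated), via 11β-methyl enone 16 (not isolated)
Conditions: LiN(iPr)2 (LDA, 2.2 equiv), THF, −78 → −40 °C; CeCl3·7H2O in MeOH, −78 °C; NaBH4, −78 °C
Reagents that add atoms: none
Why: The cross-conjugated dienolate (C1 is quaternary, so only C11 can be deprotonated) erases C11 and should be protonated kinetically from the α-face opposite C15 and the C9 chain, which turns C20 β, and immediate Luche reduction locks this centre, hydride likewise arriving from the open α-face to give the 12β-alcohol.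

Step 8
Reactants: 17 12β-allylic alcohol
Product: 19 12α-allylic alcohol, via 12α-nitrobenzoate 18 (not isolated)
Conditions: PPh3, DIAD, 4-O2NC6H4CO2H, toluene, 0 °C → rt; then K2CO3 (cat.), MeOH, rt
Reagents that add atoms: 4-nitrobenzoic acid, O=C(O)c1ccc(cc1)[N+](=O)[O-]
Why: Mitsunobu inversion (SN2 by carboxylate from the open α-face, SN2′ attack at neopentyl C14 and activation of the neopentyl 2-OH being sterically disfavoured) followed by methanolysis of the activated ester should set the 12α-configuration.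

Step 9
Reactants: 19 12α-allylic alcohol
Product: 20 12α-O-TBS ether (2β-OH free)
Conditions: TBSCl, imidazole, DMF, rt
Reagents that add atoms: tert-butyldimethylsilyl chloride, CC(C)(C)[Si](C)(C)Cl
Why: Silyl ether formation under mild conditions should select the 12-OH because the 2-OH is neopentyl, flanked by quaternary C1.

Step 10
Reactants: 20 12α-O-TBS ether
Product: 22 C7 aldehyde with 9α-O-formate (8α-OTBS, methyl ester), via furanose lactol 21 (not isolated)
Conditions: TFA–H2O (4:1), 0 °C; evaporation; NaIO4, THF–pH 7 buffer, 0 °C → rt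
Reagents that add atoms: none
Why: Acetal hydrolysis followed by periodate glycol cleavage should excise the anomeric carbon, which stays on O9 as a formate and so differentiates O9 from the later O7, while sugar C2 becomes the non-enolisable C7 aldehyde and the silylated O8 cannot take part in glycol cleavage.

Step 11
Reactants: 22 C7 aldehyde; 23 3-chloro-1-(trimethylsilyl)propyne
Product: 26 γ-lactone with 6α-chloro-propargyl side chain (C6HCl–C5≡C4–SiMe3), via chloroallenylzinc bromide 24 (not isolated), via anti chlorohydrin 25 (not isolated)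
Conditions: 23, ZnBr2, LiN(iPr)2 (LDA), THF, −78 °C; then 22, −78 → −20 °C; 1 N HCl; then PPTS (cat.), toluene, 60 °C
Reagents that add atoms: none
Why: SE2′ addition of a 3-chloroallenylzinc reagent to an aldehyde through a cyclic transition state should give the anti chlorohydrin (C6 relative to C7), the polar Felkin–Anh model (non-chelating O8 silyl ether anti to the nucleophile, C9 inside) sets C7 relative to C8, and acid-catalysed lactonisation can use only O7 because O9 is formylated.

Step 12
Reactants: 26 silylalkyne lactone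
Product: 27 terminal alkyne (seco-precursor)
Conditions: AgNO3 (10 mol %), acetone–H2O, rt
Reagents that add atoms: none
Why: Silver-catalysed protiodesilylation of the alkynylsilane runs under neutral conditions and should spare the formate, silyl ethers and lactone, and also the chloride, whose ionisation is disfavoured by the neighbouring acyloxy carbon.

Step 13
Reactants: 27 terminal alkyne; 28 ethylene
Product: 30 macrocyclic dienol (carbocycle C1–C10 closed; C16=C5–C4=C3 with 3Z; 2β-OH, 6α-Cl, 9α-OCHO, 8α- and 12α-OTBS, C13=C14), via butadiene triene 29 (not isolated)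
Conditions: RuCl2(=CHPh)(PCy3)(H2IMes) (second-generation Grubbs catalyst, 10 mol %), ethylene (1 atm), 1,4-benzoquinone (10 mol %), toluene (1 mM), 60 °C; then argon sparge, 80 °C
Reagents that add atoms: none
Why: The ruthenium methylidene adds to the terminal alkyne C5≡C4, the ruthenacyclobutene opens and turnover with ethylene gives the 2-substituted butadiene 29 (C16=C5–C4=CH2), whose monosubstituted vinyl end then undergoes diene–ene ring-closing metathesis with the C3 vinyl group and releases ethylene. The closest known reaction type is endo-selective macrocyclic ring-closing enyne metathesis under ethylene, used for ten- to fifteen-membered rings. The one ring closed is the ten-membered carbocycle C1–C10, in the endo mode (both alkyne carbons end in the ring, C16 stays exocyclic), by formation of C3=C4. No stereocentre is created; the only new stereoelement, the C3=C4 geometry, should settle as Z under reversible metathesis because an E-olefin conjugated to C5=C16 in a ten-membered ring trans-fused to ring A and to the lactone is much more strained. The step needs endo over exo mode, closure over oligomerisation and silence of the other olefins: prior conversion into 29 removes the exo path, the two trans ring fusions and the fully substituted C1 and C8 turn both chain ends toward each other at high dilution, and the hindered ring A olefin C13=C14 and the 1,1-disubstituted C5=C16 do not initiate. The free allylic 2-OH should speed loading at C3 and benzoquinone suppresses hydride-induced olefin migration.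

Step 14
Reactants: 30 macrocyclic dienol
Product: 31 3α,4α-epoxy-2β-alcohol (cis-oxirane, 3S,4R)
Conditions: VO(acac)2 (5 mol %), t-BuOOH, CH2Cl2, 0 °C
Reagents that add atoms: tert-butyl hydroperoxide, CC(C)(C)OO
Why: In this vanadium-catalysed hydroxyl-directed epoxidation A(1,3) strain of the Z-allylic alcohol keeps H2 in the olefin plane, so the 2β-OH should deliver oxygen to the outer face and give the threo epoxy alcohol, setting C3 and C4, while C5=C16 and C13=C14 have no free allylic hydroxyl.

Step 15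
Reactants: 31 epoxy alcohol
Product: 32 2-oxo-3α,4α-epoxide
Conditions: Dess–Martin periodinane, NaHCO3, CH2Cl2, 0 °C → rt
Reagents that add atoms: none
Why: Dess–Martin oxidation should act on the only free hydroxyl group and, being buffered and neutral, leave the vinyl oxirane, allylic chloride and formate intact.

Step 16
Reactants: 32 epoxy ketone
Product: 34 2α,9α-diol, via 2α-alcohol formate 33 (not isolated)
Conditions: NaBH4, CeCl3·7H2O, MeOH, −78 °C; then KHCO3, MeOH–H2O, 0 °C → rt
Reagents that add atoms: none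
Why: In this Luche-type reduction of an α,β-epoxy ketone, cerium bridging of carbonyl and oxirane oxygen (erythro rule) and the Felkin–Anh model at C1 both send hydride to the face that gives the 2α-alcohol (2S), and mild methanolysis then removes the formate, far more labile than the lactone.

Step 17
Reactants: 34 2α,9α-diol
Product: 35 2α,9α-diacetate
Conditions: Ac2O, DMAP, pyridine, rt → 40 °C
Reagents that add atoms: acetic anhydride, CC(=O)OC(C)=O
Why: DMAP-catalysed acylation should esterify the two free secondary alcohols with retention while O8 and O12 remain silylated.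

Step 18
Reactants: 35 diacetate
Product: 36 8α,12α-diol (13,14-deoxy target)
Conditions: HF·pyridine, pyridine, THF, 0 °C → rt
Reagents that add atoms: none
Why: Fluoride-driven desilylation in pyridine-buffered medium should free both hydroxyl groups without acetate migration or opening of the vinyl oxirane.

Step 19
Reactants: 36 8α,12α-diol
Product: 37 target CNP0141778.3
Conditions: mCPBA, NaHCO3, CH2Cl2, 0 °C
Reagents that add atoms: 3-chloroperoxybenzoic acid, O=C(OO)c1cccc(Cl)c1
Why: Hydroxyl-directed peracid epoxidation by the 12α-OH, on the face that is also sterically open because axial C15 and C20 shield the β-face, should set C13 and C14 as the α-oxirane, while C5=C16 is deactivated by the allylic chloride and the oxirane.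

Compound list
1 | (E)-4-(dimethylamino)but-3-en-2-one | CC(=O)/C=C/N(C)C | starting material
2 | (E)-1-(dimethylamino)pent-1-en-3-one | CCC(=O)/C=C/N(C)C | intermediate
3 | (1E,3Z)-3-(TBS-oxy)-N,N-dimethylpenta-1,3-dien-1-amine | C/C=C(O[Si](C)(C)C(C)(C)C)/C=C/N(C)C | intermediate
4 | 1,2:5,6-di-O-isopropylidene-α-D-ribo-hexofuranos-3-ulose | CC1(C)OC[C@@H](O1)[C@H]2O[C@@H]3OC(C)(C)O[C@@H]3C2=O | starting material
5 | methyl propanoate | CCC(=O)OC | starting material
6 | lithium aldolate | CC1(C)OC[C@@H](O1)[C@H]2O[C@@H]3OC(C)(C)O[C@@H]3[C@@]2([O-])[C@@H](C)C(=O)OC.[Li+] | intermediate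
7 | branched allofuranose TBS ether, methyl ester | CC1(C)OC[C@@H](O1)[C@H]2O[C@@H]3OC(C)(C)O[C@@H]3[C@@]2(O[Si](C)(C)C(C)(C)C)[C@@H](C)C(=O)OC | intermediate
8 | C10 aldehyde | O=C[C@H]1O[C@@H]2OC(C)(C)O[C@@H]2[C@@]1(O[Si](C)(C)C(C)(C)C)[C@@H](C)C(=O)OC | intermediate
9 | 2-(triphenylphosphoranylidene)propanal | CC(C=O)=P(c1ccccc1)(c1ccccc1)c1ccccc1 | starting material
10 | (E)-enal | O=C/C(C)=C/[C@H]1O[C@@H]2OC(C)(C)O[C@@H]2[C@@]1(O[Si](C)(C)C(C)(C)C)[C@@H](C)C(=O)OC | intermediate
11 | vinylmagnesium bromide | C=C[Mg]Br | starting material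
12 | Diels–Alder adduct (14α-NMe2, 11α-Me, C12 silyl enol ether, C2 aldehyde) | O=C[C@]1(C)[C@H]([C@H](C)C(O[Si](C)(C)C(C)(C)C)=C[C@@H]1N(C)C)[C@H]2O[C@@H]3OC(C)(C)O[C@@H]3[C@@]2(O[Si](C)(C)C(C)(C)C)[C@@H](C)C(=O)OC | intermediate
13 | 2β-vinyl carbinol of 12 | C=C[C@H](O)[C@]1(C)[C@H]([C@H](C)C(O[Si](C)(C)C(C)(C)C)=C[C@@H]1N(C)C)[C@H]2O[C@@H]3OC(C)(C)O[C@@H]3[C@@]2(O[Si](C)(C)C(C)(C)C)[C@@H](C)C(=O)OC | intermediate
14 | ring A enone, 11α-Me | C=C[C@H](O)[C@]1(C)[C@H]([C@H](C)C(=O)C=C1)[C@H]2O[C@@H]3OC(C)(C)O[C@@H]3[C@@]2(O[Si](C)(C)C(C)(C)C)[C@@H](C)C(=O)OC | intermediate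
15 | dilithium alkoxide dienolate | [Li+].[Li+].C=C[C@H]([O-])[C@]1(C)[C@H](C(C)=C([O-])C=C1)[C@H]2O[C@@H]3OC(C)(C)O[C@@H]3[C@@]2(O[Si](C)(C)C(C)(C)C)[C@@H](C)C(=O)OC | intermediate
16 | ring A enone, 11β-Me | C=C[C@H](O)[C@]1(C)[C@H]([C@@H](C)C(=O)C=C1)[C@H]2O[C@@H]3OC(C)(C)O[C@@H]3[C@@]2(O[Si](C)(C)C(C)(C)C)[C@@H](C)C(=O)OC | intermediate
17 | 11β-Me, 12β-allylic alcohol | C=C[C@H](O)[C@]1(C)[C@H]([C@@H](C)[C@@H](O)C=C1)[C@H]2O[C@@H]3OC(C)(C)O[C@@H]3[C@@]2(O[Si](C)(C)C(C)(C)C)[C@@H](C)C(=O)OC | intermediate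
18 | 12α-(4-nitrobenzoate) | C=C[C@H](O)[C@]1(C)[C@H]([C@@H](C)[C@H](OC(=O)c2ccc(cc2)[N+](=O)[O-])C=C1)[C@H]2O[C@@H]3OC(C)(C)O[C@@H]3[C@@]2(O[Si](C)(C)C(C)(C)C)[C@@H](C)C(=O)OC | intermediate
19 | 12α-allylic alcohol | C=C[C@H](O)[C@]1(C)[C@H]([C@@H](C)[C@H](O)C=C1)[C@H]2O[C@@H]3OC(C)(C)O[C@@H]3[C@@]2(O[Si](C)(C)C(C)(C)C)[C@@H](C)C(=O)OC | intermediate
20 | 12α-O-TBS ether | C=C[C@H](O)[C@]1(C)[C@H]([C@@H](C)[C@H](O[Si](C)(C)C(C)(C)C)C=C1)[C@H]2O[C@@H]3OC(C)(C)O[C@@H]3[C@@]2(O[Si](C)(C)C(C)(C)C)[C@@H](C)C(=O)OC | intermediate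
21 | furanose lactol (anomeric mixture) | C=C[C@H](O)[C@]1(C)[C@H]([C@@H](C)[C@H](O[Si](C)(C)C(C)(C)C)C=C1)[C@H]2OC(O)[C@H](O)[C@@]2(O[Si](C)(C)C(C)(C)C)[C@@H](C)C(=O)OC | intermediate
22 | C7 aldehyde, 9-O-formate | C=C[C@H](O)[C@]1(C)[C@H]([C@@H](C)[C@H](O[Si](C)(C)C(C)(C)C)C=C1)[C@@H](OC=O)[C@](C=O)(O[Si](C)(C)C(C)(C)C)[C@@H](C)C(=O)OC | intermediate
23 | 3-chloro-1-(trimethylsilyl)propyne | C[Si](C)(C)C#CCCl | starting material
24 | 3-chloro-1-(trimethylsilyl)allenylzinc bromide (racemic, labile axis) | C[Si](C)(C)C([Zn]Br)=C=CCl | intermediate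
25 | anti chlorohydrin | C=C[C@H](O)[C@]1(C)[C@H]([C@@H](C)[C@H](O[Si](C)(C)C(C)(C)C)C=C1)[C@@H](OC=O)[C@]([C@@H](O)[C@H](C#C[Si](C)(C)C)Cl)(O[Si](C)(C)C(C)(C)C)[C@@H](C)C(=O)OC | intermediate
26 | γ-lactone, silylalkyne | C=C[C@H](O)[C@]1(C)[C@H]([C@@H](C)[C@H](O[Si](C)(C)C(C)(C)C)C=C1)[C@@H](OC=O)[C@]2(O[Si](C)(C)C(C)(C)C)[C@@H](C)C(=O)O[C@H]2[C@H](C#C[Si](C)(C)C)Cl | intermediate
27 | γ-lactone, terminal alkyne (seco-precursor) | C=C[C@H](O)[C@]1(C)[C@H]([C@@H](C)[C@H](O[Si](C)(C)C(C)(C)C)C=C1)[C@@H](OC=O)[C@]2(O[Si](C)(C)C(C)(C)C)[C@@H](C)C(=O)O[C@H]2[C@H](C#C)Cl | intermediate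
28 | ethylene | C=C | starting material
29 | 2-substituted butadiene triene | C=C[C@H](O)[C@]1(C)[C@H]([C@@H](C)[C@H](O[Si](C)(C)C(C)(C)C)C=C1)[C@@H](OC=O)[C@]2(O[Si](C)(C)C(C)(C)C)[C@@H](C)C(=O)O[C@H]2[C@H](C(=C)C=C)Cl | intermediate
30 | macrocyclic (3Z)-dienol | C=C1/C=C\[C@H](O)[C@]2(C)[C@H]([C@@H](C)[C@H](O[Si](C)(C)C(C)(C)C)C=C2)[C@@H](OC=O)[C@]2(O[Si](C)(C)C(C)(C)C)[C@@H](C)C(=O)O[C@H]2[C@H]1Cl | intermediate
31 | 3α,4α-epoxy-2β-alcohol | C=C1[C@H]2O[C@H]2[C@H](O)[C@]2(C)[C@H]([C@@H](C)[C@H](O[Si](C)(C)C(C)(C)C)C=C2)[C@@H](OC=O)[C@]2(O[Si](C)(C)C(C)(C)C)[C@@H](C)C(=O)O[C@H]2[C@H]1Cl | intermediate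
32 | 2-oxo-3α,4α-epoxide | C=C1[C@H]2O[C@H]2C(=O)[C@]2(C)[C@H]([C@@H](C)[C@H](O[Si](C)(C)C(C)(C)C)C=C2)[C@@H](OC=O)[C@]2(O[Si](C)(C)C(C)(C)C)[C@@H](C)C(=O)O[C@H]2[C@H]1Cl | intermediate
33 | 2α-alcohol, 9-O-formate | C=C1[C@H]2O[C@H]2[C@@H](O)[C@]2(C)[C@H]([C@@H](C)[C@H](O[Si](C)(C)C(C)(C)C)C=C2)[C@@H](OC=O)[C@]2(O[Si](C)(C)C(C)(C)C)[C@@H](C)C(=O)O[C@H]2[C@H]1Cl | intermediate
34 | 2α,9α-diol | C=C1[C@H]2O[C@H]2[C@@H](O)[C@]2(C)[C@H]([C@@H](C)[C@H](O[Si](C)(C)C(C)(C)C)C=C2)[C@@H](O)[C@]2(O[Si](C)(C)C(C)(C)C)[C@@H](C)C(=O)O[C@H]2[C@H]1Cl | intermediate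
35 | 2α,9α-diacetate | C=C1[C@H]2O[C@H]2[C@@H](OC(C)=O)[C@]2(C)[C@H]([C@@H](C)[C@H](O[Si](C)(C)C(C)(C)C)C=C2)[C@@H](OC(C)=O)[C@]2(O[Si](C)(C)C(C)(C)C)[C@@H](C)C(=O)O[C@H]2[C@H]1Cl | intermediate
36 | 8α,12α-diol, C13=C14 olefin | C=C1[C@H]2O[C@H]2[C@@H](OC(C)=O)[C@]2(C)[C@H]([C@@H](C)[C@H](O)C=C2)[C@@H](OC(C)=O)[C@]2(O)[C@@H](C)C(=O)O[C@H]2[C@H]1Cl | intermediate
37 | CNP0141778.3 | C=C1[C@H]2O[C@H]2[C@@H](OC(C)=O)[C@]2(C)[C@H]([C@@H](C)[C@H](O)[C@@H]3O[C@@H]32)[C@@H](OC(C)=O)[C@]2(O)[C@@H](C)C(=O)O[C@H]2[C@H]1Cl | target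

Total step count: 19. Longest linear sequence: 17 steps (steps 3–19, from 4).

Steps most likely to fail

1. Step 13 (key step).
- What may go wrong: intermolecular metathesis (oligomerisation) may outrun closure of the strained ring, or the sequence may stall at the open triene.
- Fallback, from 27 back to 32: the allylic alcohol is oxidised with MnO2 to vinyl ketone F1. Under the same ruthenium catalyst and ethylene this should pass through triene ketone F2 to macrocyclic cross-conjugated dienone F3. An enone terminus does not homodimerise, and a trigonal C2 removes one transannular contact. Weitz–Scheffer epoxidation of the enone double bond C3=C4 (t-BuOOH, DBU) from the outer face then gives epoxy ketone 32 directly, so steps 14 and 15 are skipped.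

2. Step 7.
- What may go wrong: facial selectivity in the protonation of the lithium dienolate may be poor, or C11 may re-equilibrate before the ketone is reduced.
- Fallback, from 14 back to 16: soft enolisation (Me3SiOTf, Et3N) gives the isolable bis(trimethylsilyl) dienol ether F4. It is protonated under reagent control with the matched enantiomer of the BINOL·SnCl4 Brønsted acid at −78 °C. Mild acidic work-up removes the 2-O-silyl group and gives the 11β-methyl enone 16, now isolated, which is reduced to 17 under the Luche conditions of step 7.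

3. Step 6.
- What may go wrong: cycloaddition to the hindered trisubstituted enal may be slow, letting hetero-cycloaddition at the formyl group or decay of the amino diene compete.

Further compounds
F1 | step 13 | vinyl ketone | C=CC(=O)[C@]1(C)[C@H]([C@@H](C)[C@H](O[Si](C)(C)C(C)(C)C)C=C1)[C@@H](OC=O)[C@]2(O[Si](C)(C)C(C)(C)C)[C@@H](C)C(=O)O[C@H]2[C@H](C#C)Cl
F2 | step 13 | triene ketone | C=CC(=O)[C@]1(C)[C@H]([C@@H](C)[C@H](O[Si](C)(C)C(C)(C)C)C=C1)[C@@H](OC=O)[C@]2(O[Si](C)(C)C(C)(C)C)[C@@H](C)C(=O)O[C@H]2[C@H](C(=C)C=C)Cl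
F3 | step 13 | macrocyclic cross-conjugated dienone | C=C1/C=C\C(=O)[C@]2(C)[C@H]([C@@H](C)[C@H](O[Si](C)(C)C(C)(C)C)C=C2)[C@@H](OC=O)[C@]2(O[Si](C)(C)C(C)(C)C)[C@@H](C)C(=O)O[C@H]2[C@H]1Cl
F4 | step 7 | bis(trimethylsilyl) dienol ether | C=C[C@H](O[Si](C)(C)C)[C@]1(C)[C@H](C(C)=C(O[Si](C)(C)C)C=C1)[C@H]2O[C@@H]3OC(C)(C)O[C@@H]3[C@@]2(O[Si](C)(C)C(C)(C)C)[C@@H](C)C(=O)OC
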